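**Retrosynthetic overview**
1. Ring atoms are numbered C1 (CH bearing isopropenyl), C2, C3=C4(CO2Me), C5(OH), C6(=O), C7, C8(OH)(Me), C9, furan C10–C13 (O bridges C10/C13, C12 bears CO2Me), C14.
2. The C5–OH is installed last, by reagent-controlled hydroxylation of the C6-ketone enolate of the 5-deoxy macrocycle.
3. The 14-membered ring (formed last) is closed at C3=C4 by intramolecular Wittig olefination of a C4 phosphorane onto the C3 aldehyde.
4. C6 enters as CO by carbonylative ring expansion of the C7–C8 oxirane to a β-lactone, which carries the C8 carbinol through. The lactone is opened at the acyl carbon by a one-carbon ylide (C5) and relayed to the C4 phosphorane.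
5. The furan (formed first) comes from Feist–Bénary annulation of a β-keto ester made from (S)-4-isopropenyl-δ-valerolactone (Rh conjugate addition sets C1). C9–C10 comes from a furyl Grignard and (R)-2-methylepichlorohydrin.

Assumption: potassium isopropenyltrifluoroborate (2) and (R)-2-(chloromethyl)-2-methyloxirane (10) are purchased.

**Step 1**
Reactants: 1 5,6-dihydro-2H-pyran-2-one; 2 potassium trifluoro(prop-1-en-2-yl)borate
Product: 3 (4S)-4-(prop-1-en-2-yl)oxan-2-one
Conditions: [Rh(cod)2]PF6 (3 mol %), (S)-BINAP (3.3 mol %), toluene/H2O 4:1, 105 °C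
Reagents that add atoms: none
Why: Rh(I)/BINAP asymmetric conjugate addition (Hayashi–Miyaura type) delivers the alkenyl group to the enoate face selected by (S)-BINAP, the sense that gives (S)-3-substituted cyclohexanones, and so sets C1 as S.

**Step 2**
Reactants: 3 (4S)-4-(prop-1-en-2-yl)oxan-2-one; 4 methyl acetate
Product: 5 methyl (5S)-7-hydroxy-3-oxo-5-(prop-1-en-2-yl)heptanoate (in equilibrium with its cyclic hemiketal)
Conditions: LDA (2.4 equiv), MeOAc (2.4 equiv), THF, −78 °C; add 3, −78 to −30 °C; AcOH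
Reagents that add atoms: none
Why: Crossed Claisen acylation of the lithium ester enolate by the lactone stops at the β-keto ester enolate, so there is no over-addition and C1 is untouched.

**Step 3**
Reactants: 5 methyl (5S)-7-hydroxy-3-oxo-5-(prop-1-en-2-yl)heptanoate; 6 chloroacetaldehyde
Product: 7 methyl 2-[(2S)-4-hydroxy-2-(prop-1-en-2-yl)butyl]furan-3-carboxylate
Conditions: ClCH2CHO (45% aq., 1.5 equiv), pyridine, 50 °C
Reagents that add atoms: none
Why: Feist–Bénary furan synthesis, in which C12 adds to the aldehyde (aldol), the enol oxygen displaces chloride and dehydration gives the 2,3-disubstituted furan with C10–H free.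

**Step 4**
Reactants: 7 methyl 2-[(2S)-4-hydroxy-2-(prop-1-en-2-yl)butyl]furan-3-carboxylate
Product: 9 methyl 5-bromo-2-[(2S)-2-(prop-1-en-2-yl)-4-(triethylsilyloxy)butyl]furan-3-carboxylate, via bromofuran alcohol 8 (not isolated)
Conditions: NBS (1.0 equiv), DMF, −20 °C, dark; then imidazole, TESCl, 0 °C
Reagents that add atoms: N-bromosuccinimide O=C1CCC(=O)N1Br; chlorotriethylsilane CC[Si](Cl)(CC)CC
Why: Electrophilic aromatic bromination takes the only free furan α-position (C10) faster than the 1,1-disubstituted alkene reacts at −20 °C, and silylation masks the primary alcohol for the organometallic and Lewis-acid steps.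

**Step 5**
Reactants: 9 methyl 5-bromo-2-[(2S)-2-(prop-1-en-2-yl)-4-(triethylsilyloxy)butyl]furan-3-carboxylate; 10 (2R)-2-(chloromethyl)-2-methyloxirane
Product: 13 methyl 5-{[(2R)-2-methyloxiran-2-yl]methyl}-2-[(2S)-2-(prop-1-en-2-yl)-4-(triethylsilyloxy)butyl]furan-3-carboxylate, via furyl Grignard 11 (not isolated), via chlorohydrin 12 (not isolated)
Conditions: i-PrMgCl·LiCl, THF, −40 °C; CuI (10 mol %), 10 (1.5 equiv), −40 to −10 °C; then t-BuOK, 0 °C
Reagents that add atoms: none
Why: Br/Mg exchange tolerates the ester at −40 °C, Cu-catalysed SN2 opening occurs at the oxirane CH2 (C9) and not at the neopentyl-type CH2Cl, and Williamson closure of the chlorohydrin forms the new oxirane without breaking the C8–O bond, so C8 keeps the configuration of 10.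

**Step 6**
Reactants: 13 methyl 5-{[(2R)-2-methyloxiran-2-yl]methyl}-2-[(2S)-2-(prop-1-en-2-yl)-4-(triethylsilyloxy)butyl]furan-3-carboxylate
Product: 14 methyl 5-{[(2R)-2-methyl-4-oxooxetan-2-yl]methyl}-2-[(2S)-2-(prop-1-en-2-yl)-4-(triethylsilyloxy)butyl]furan-3-carboxylate
Conditions: [(salph)Al(THF)2][Co(CO)4] (5 mol %), CO (60 bar), DME, 40 °C
Reagents that add atoms: carbon monoxide [C-]#[O+]
Why: Ring-expansion carbonylation of an epoxide (Lewis acid/[Co(CO)4]− catalysis), in which cobaltate opens the activated oxirane by SN2 at CH2 (C7), CO inserts and the C8 alkoxide closes on the acyl cobalt, installs C6 with retention at quaternary C8.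

**Step 7**
Reactants: 14 methyl 5-{[(2R)-2-methyl-4-oxooxetan-2-yl]methyl}-2-[(2S)-2-(prop-1-en-2-yl)-4-(triethylsilyloxy)butyl]furan-3-carboxylate
Product: 17 methyl 5-[(2R)-2-hydroxy-7-methoxy-2-methyl-4,7-dioxo-6-(triphenyl-λ5-phosphanylidene)heptyl]-2-[(2S)-4-hydroxy-2-(prop-1-en-2-yl)butyl]furan-3-carboxylate, via keto sulfoxonium ylide 15 (not isolated), via bromoketone 16 (not isolated)
Conditions: Me3S(O)I (1.2 equiv), t-BuOK, THF, 65 °C then 0 °C, add 14; then LiBr, MsOH (1.3 equiv), THF/MeOH, 0 to 25 °C; then Ph3P=CHCO2Me (2.5 equiv), 25 °C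
Reagents that add atoms: trimethylsulfoxonium iodide C[S+](C)(C)=O.[I-]; methyl (triphenylphosphoranylidene)acetate COC(=O)C=P(c1ccccc1)(c1ccccc1)c1ccccc1
Why: Proposed new method: dimethylsulfoxonium methylide attacks the strained β-lactone at the carbonyl (alkyl–O attack is blocked by the quaternary β-carbon) and the released tertiary alkoxide deprotonates the keto sulfoxonium salt, so one equivalent of ylide gives the neutral β-keto sulfoxonium ylide; protonation and bromide displacement of DMSO (with TES methanolysis) then give the bromoketone, which C-alkylates the stabilised phosphorane with transylidation; the closest known reactions are acylation of sulfoxonium methylide by esters and N-acyl β-lactams, HX conversion of keto sulfoxonium ylides into α-halo ketones, and alkylation of Ph3P=CHCO2R by phenacyl bromides.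

**Step 8**
Reactants: 17 methyl 5-[(2R)-2-hydroxy-7-methoxy-2-methyl-4,7-dioxo-6-(triphenyl-λ5-phosphanylidene)heptyl]-2-[(2S)-4-hydroxy-2-(prop-1-en-2-yl)butyl]furan-3-carboxylate
Product: 19 dimethyl (3S,5E,10R)-10-hydroxy-10-methyl-8-oxo-3-(prop-1-en-2-yl)-15-oxabicyclo[10.2.1]pentadeca-1(14),5,12-triene-6,14-dicarboxylate, via aldehyde 18 (not isolated)
Conditions: IBX (3 equiv), DMSO/THF, 45 °C, syringe-pump addition of 17 (final 2 mM)
Reagents that add atoms: none
Why: One-pot IBX oxidation–Wittig olefination oxidises only the primary alcohol, and the α-substituted ester-stabilised ylide closes the 14-membered ring under high dilution to the (E)-trisubstituted enoate (ester trans to C2).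

**Step 9**
Reactants: 19 dimethyl (3S,5E,10R)-10-hydroxy-10-methyl-8-oxo-3-(prop-1-en-2-yl)-15-oxabicyclo[10.2.1]pentadeca-1(14),5,12-triene-6,14-dicarboxylate
Product: 23 dimethyl (3S,5E,7S,10R)-7,10-dihydroxy-10-methyl-8-oxo-3-(prop-1-en-2-yl)-15-oxabicyclo[10.2.1]pentadeca-1(14),5,12-triene-6,14-dicarboxylate, via TMS ether 20 (not isolated), via sodium dienolate 21 (not isolated), via hydroxylated TMS ether 22 (not isolated)
Conditions: TMSOTf (1.1 equiv), Et3N, CH2Cl2, −78 °C; NaHMDS (2.2 equiv), THF, −78 °C; (+)-[(8,8-dichlorocamphoryl)sulfonyl]oxaziridine, −78 °C; AcOH; citric acid, MeOH, 0 °C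
Reagents that add atoms: (+)-[(8,8-dichlorocamphoryl)sulfonyl]oxaziridine CC1(C)C2CCC13CS(=O)(=O)N1OC31C2(Cl)Cl
Why: Davis enolate hydroxylation removes the most acidic C5–H (between the ketone and C3=C4) and oxidises the Z(O)-dienolate at C5 under reagent control, the (+)-reagent giving (S)-acyloins from Z-enolates of acyclic ketones, while the transient TMS ether (removed by mild acid) prevents retro-aldol at C8.

**Compound list**
1 | 5,6-dihydro-2H-pyran-2-one | O=C1C=CCCO1 | starting material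
2 | potassium trifluoro(prop-1-en-2-yl)borate | C=C(C)[B-](F)(F)F.[K+] | starting material
3 | (4S)-4-(prop-1-en-2-yl)oxan-2-one | C=C(C)[C@H]1CCOC(=O)C1 | intermediate
4 | methyl acetate | CC(=O)OC | starting material
5 | methyl (5S)-7-hydroxy-3-oxo-5-(prop-1-en-2-yl)heptanoate | COC(=O)CC(=O)C[C@H](CCO)C(C)=C | intermediate
6 | chloroacetaldehyde | ClCC=O | starting material
7 | methyl 2-[(2S)-4-hydroxy-2-(prop-1-en-2-yl)butyl]furan-3-carboxylate | COC(=O)c1ccoc1C[C@H](CCO)C(C)=C | intermediate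
8 | methyl 5-bromo-2-[(2S)-4-hydroxy-2-(prop-1-en-2-yl)butyl]furan-3-carboxylate (not isolated) | COC(=O)c1cc(Br)oc1C[C@H](CCO)C(C)=C | intermediate
9 | methyl 5-bromo-2-[(2S)-2-(prop-1-en-2-yl)-4-(triethylsilyloxy)butyl]furan-3-carboxylate | COC(=O)c1cc(Br)oc1C[C@H](CCO[Si](CC)(CC)CC)C(C)=C | intermediate
10 | (2R)-2-(chloromethyl)-2-methyloxirane | ClC[C@]1(C)OC1 | starting material
11 | 5-chloromagnesio analogue of 9 (furyl Grignard, not isolated) | COC(=O)c1cc([Mg]Cl)oc1C[C@H](CCO[Si](CC)(CC)CC)C(C)=C | intermediate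
12 | methyl 5-[(2R)-3-chloro-2-hydroxy-2-methylpropyl]-2-[(2S)-2-(prop-1-en-2-yl)-4-(triethylsilyloxy)butyl]furan-3-carboxylate (present as its alkoxide, not isolated) | COC(=O)c1cc(C[C@@](C)(O)CCl)oc1C[C@H](CCO[Si](CC)(CC)CC)C(C)=C | intermediate
13 | methyl 5-{[(2R)-2-methyloxiran-2-yl]methyl}-2-[(2S)-2-(prop-1-en-2-yl)-4-(triethylsilyloxy)butyl]furan-3-carboxylate | COC(=O)c1cc(C[C@]2(C)CO2)oc1C[C@H](CCO[Si](CC)(CC)CC)C(C)=C | intermediate
14 | methyl 5-{[(2R)-2-methyl-4-oxooxetan-2-yl]methyl}-2-[(2S)-2-(prop-1-en-2-yl)-4-(triethylsilyloxy)butyl]furan-3-carboxylate | COC(=O)c1cc(C[C@]2(C)CC(=O)O2)oc1C[C@H](CCO[Si](CC)(CC)CC)C(C)=C | intermediate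
15 | methyl 5-[(2R)-5-(dimethyloxo-λ6-sulfanylidene)-2-hydroxy-2-methyl-4-oxopentyl]-2-[(2S)-2-(prop-1-en-2-yl)-4-(triethylsilyloxy)butyl]furan-3-carboxylate (not isolated) | COC(=O)c1cc(C[C@@](C)(O)CC(=O)[CH-][S+](C)(C)=O)oc1C[C@H](CCO[Si](CC)(CC)CC)C(C)=C | intermediate
16 | methyl 5-[(2R)-5-bromo-2-hydroxy-2-methyl-4-oxopentyl]-2-[(2S)-4-hydroxy-2-(prop-1-en-2-yl)butyl]furan-3-carboxylate (not isolated) | COC(=O)c1cc(C[C@@](C)(O)CC(=O)CBr)oc1C[C@H](CCO)C(C)=C | intermediate
17 | methyl 5-[(2R)-2-hydroxy-7-methoxy-2-methyl-4,7-dioxo-6-(triphenyl-λ5-phosphanylidene)heptyl]-2-[(2S)-4-hydroxy-2-(prop-1-en-2-yl)butyl]furan-3-carboxylate | COC(=O)c1cc(C[C@@](C)(O)CC(=O)CC(C(=O)OC)=P(c2ccccc2)(c2ccccc2)c2ccccc2)oc1C[C@H](CCO)C(C)=C | intermediate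
18 | methyl 5-[(2R)-2-hydroxy-7-methoxy-2-methyl-4,7-dioxo-6-(triphenyl-λ5-phosphanylidene)heptyl]-2-[(2R)-4-oxo-2-(prop-1-en-2-yl)butyl]furan-3-carboxylate (not isolated; same spatial arrangement at C1, descriptor changes by CIP) | COC(=O)c1cc(C[C@@](C)(O)CC(=O)CC(C(=O)OC)=P(c2ccccc2)(c2ccccc2)c2ccccc2)oc1C[C@H](CC=O)C(C)=C | intermediate
19 | dimethyl (3S,5E,10R)-10-hydroxy-10-methyl-8-oxo-3-(prop-1-en-2-yl)-15-oxabicyclo[10.2.1]pentadeca-1(14),5,12-triene-6,14-dicarboxylate (5-deoxy target) | C=C(C)[C@H]1C/C=C(/C(=O)OC)CC(=O)C[C@](C)(O)CC2=CC(C(=O)OC)=C(C1)O2 | intermediate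
20 | C8-O-trimethylsilyl ether of 19 (not isolated) | C=C(C)[C@H]1C/C=C(/C(=O)OC)CC(=O)C[C@](C)(O[Si](C)(C)C)CC2=CC(C(=O)OC)=C(C1)O2 | intermediate
21 | sodium Z(O)-dienolate (C5=C6) of 20 (not isolated) | C=C(C)[C@H]1C/C=C(/C(=O)OC)\C=C(/[O-])C[C@](C)(O[Si](C)(C)C)CC2=CC(C(=O)OC)=C(C1)O2.[Na+] | intermediate
22 | C8-O-trimethylsilyl ether of 23 (5S, not isolated) | C=C(C)[C@H]1C/C=C(/C(=O)OC)[C@H](O)C(=O)C[C@](C)(O[Si](C)(C)C)CC2=CC(C(=O)OC)=C(C1)O2 | intermediate
23 | dimethyl (3S,5E,7S,10R)-7,10-dihydroxy-10-methyl-8-oxo-3-(prop-1-en-2-yl)-15-oxabicyclo[10.2.1]pentadeca-1(14),5,12-triene-6,14-dicarboxylate (CNP0225662.1) | C=C(C)[C@H]1C/C=C(/C(=O)OC)[C@H](O)C(=O)C[C@](C)(O)CC2=CC(C(=O)OC)=C(C1)O2 | target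

**Step count and risk**
Total steps: 9. Longest linear sequence: 9 (fully linear from 1).

Three steps most likely to fail:

Step 7 (proposed new step). The ylide may attack the furan ester, or the telescoped bromide exchange and ylide alkylation may not run cleanly in one flask. The fallback uses known chemistry and sets out from 14. Aminolysis of the β-lactone with Me(MeO)NH·HCl and i-PrMgCl gives the β-hydroxy Weinreb amide F1. Homologation with LiCH2Br (CH2Br2, MeLi·LiBr, −78 °C) gives the bromomethyl ketone TES ether F2. PPTS in MeOH removes the TES group and returns to the route at 16, which is then isolated and treated with Ph3P=CHCO2Me as in the last stage of step 7.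

Step 8 (macrocyclisation). Oligomerisation or poor E/Z control in the ylide ring closure are the risks. The fallback sets out from 16 (step 7 stopped at the bromoketone). Alkylation of sodium trimethyl phosphonoacetate gives the phosphonate F3 (epimers at the phosphonate carbon). Dess–Martin oxidation of the primary alcohol gives the aldehyde phosphonate F4. Intramolecular Horner–Wadsworth–Emmons closure under Masamune–Roush conditions (LiCl, DBU, MeCN, 1 mM) returns to the route at 19.

Step 9 (C5 hydroxylation). The sense of induction depends on the enolate geometry imposed by the ring, which is assumed Z(O) and is not established, and retro-aldol at C8 is possible. The fallback sets out from 19. TESOTf and Et3N give the bis-silylated dienol ether F5. Catalyst-controlled Shi epoxidation (fructose-derived ketone, using whichever enantiomer furnishes 5S; Oxone, pH 10.5, 0 °C) with silyl migration gives the bis-TES ether of the target F6. HF·pyridine returns to the route at 23.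

**Further compounds**
F1 | step 7 | methyl 5-{(2R)-2-hydroxy-4-[methoxy(methyl)amino]-2-methyl-4-oxobutyl}-2-[(2S)-2-(prop-1-en-2-yl)-4-(triethylsilyloxy)butyl]furan-3-carboxylate | COC(=O)c1cc(C[C@@](C)(O)CC(=O)N(C)OC)oc1C[C@H](CCO[Si](CC)(CC)CC)C(C)=C
F2 | step 7 | methyl 5-[(2R)-5-bromo-2-hydroxy-2-methyl-4-oxopentyl]-2-[(2S)-2-(prop-1-en-2-yl)-4-(triethylsilyloxy)butyl]furan-3-carboxylate | COC(=O)c1cc(C[C@@](C)(O)CC(=O)CBr)oc1C[C@H](CCO[Si](CC)(CC)CC)C(C)=C
F3 | step 8 | methyl 5-[(2R)-6-(dimethoxyphosphoryl)-2-hydroxy-7-methoxy-2-methyl-4,7-dioxoheptyl]-2-[(2S)-4-hydroxy-2-(prop-1-en-2-yl)butyl]furan-3-carboxylate | COC(=O)c1cc(C[C@@](C)(O)CC(=O)CC(C(=O)OC)P(=O)(OC)OC)oc1C[C@H](CCO)C(C)=C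
F4 | step 8 | methyl 5-[(2R)-6-(dimethoxyphosphoryl)-2-hydroxy-7-methoxy-2-methyl-4,7-dioxoheptyl]-2-[(2R)-4-oxo-2-(prop-1-en-2-yl)butyl]furan-3-carboxylate | COC(=O)c1cc(C[C@@](C)(O)CC(=O)CC(C(=O)OC)P(=O)(OC)OC)oc1C[C@H](CC=O)C(C)=C
F5 | step 9 | C8-O-triethylsilyl C6-O-triethylsilyl Z(O)-dienol ether of 19 | C=C(C)[C@H]1C/C=C(/C(=O)OC)\C=C(/O[Si](CC)(CC)CC)C[C@](C)(O[Si](CC)(CC)CC)CC2=CC(C(=O)OC)=C(C1)O2
F6 | step 9 | C5-O,C8-O-bis(triethylsilyl) ether of 23 | C=C(C)[C@H]1C/C=C(/C(=O)OC)[C@H](O[Si](CC)(CC)CC)C(=O)C[C@](C)(O[Si](CC)(CC)CC)CC2=CC(C(=O)OC)=C(C1)O2
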